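**Plan**
- Retrosynthesis: cut the two caffeoyl ester C–O bonds (O1, O3). Then undo a 1,2-shift at C1 of the cyclohexane: C1 carries both OH and CO2H and lies between two ring CH2 groups (C2, C6), which is the retron of a benzilic acid rearrangement of a cycloheptane-1,2-dione.
- The dione comes from a cycloheptene (C=C cut by ring-closing metathesis), and the diene from a terminal epoxide plus a vinyl nucleophile.
- Forward: 2-deoxy-D-glucose → acyclic 1,8-diene → cycloheptene → 1,2-dione → ring contraction to the cyclohexane → bis-acylation → global deprotection.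
- Stereochemistry: C5, C4, C3 of the target are C3, C4, C5 of 2-deoxy-D-glucose and are never touched. C1 is set in the contraction, steered by the trans-fused 4,5-acetonide (temporary ring, removed at the end) and the axial 3-benzyloxy group.
- Convergence: both cis-diol isomers from the dihydroxylation, and both modes of hydroxide attack on the dione, lead to the same product.

Key step: step 10

Remark: ring positions are named with quinic acid numbering (C1 bears OH and CO2H; O3 is cis and O5 trans to O4). 2-Deoxy-D-glucose, caffeic acid and all reagents are taken as commercial.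

**Step 1**
Reactants: 1 2-deoxy-D-glucose
Product: 2 (2R,3S,4R)-hept-6-ene-1,2,3,4-tetrol
Conditions: Ph3PCH3Br (4 equiv), KOt-Bu (4 equiv), THF, 0 °C to rt
Reagents that add atoms: methyltriphenylphosphonium bromide C[P+](c1ccccc1)(c1ccccc1)c1ccccc1.[Br-]
Why: Wittig methylenation of the open-chain aldehyde in equilibrium with the lactol, a standard reaction of unprotected 2-deoxy aldoses (no α-oxygen to eliminate); no stereocentre is formed and C3–C5 of the sugar are carried over unchanged.

**Step 2**
Reactants: 2 (2R,3S,4R)-hept-6-ene-1,2,3,4-tetrol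
Product: 3 (4S,4'R,5R)-2,2,2',2'-tetramethyl-5-(prop-2-en-1-yl)-4,4'-bi(1,3-dioxolane)
Conditions: 2,2-dimethoxypropane, TsOH (cat.), acetone, rt
Reagents that add atoms: 2,2-dimethoxypropane COC(C)(C)OC
Why: thermodynamic acetonide formation should pair the terminal 1,2-diol and the threo 3,4-diol as two dioxolanes (the internal one trans-disubstituted), the only bis-acetal without a cis-dioxolane or a dioxane; no stereocentre changes.

**Step 3**
Reactants: 3 (4S,4'R,5R)-2,2,2',2'-tetramethyl-5-(prop-2-en-1-yl)-4,4'-bi(1,3-dioxolane)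
Product: 4 (1R)-1-[(4R,5R)-2,2-dimethyl-5-(prop-2-en-1-yl)-1,3-dioxolan-4-yl]ethane-1,2-diol
Conditions: 70% aq. AcOH, rt
Reagents that add atoms: none
Why: selective hydrolysis of the terminal monosubstituted dioxolane, which is cleaved faster than the internal trans-4,5-disubstituted one (classical kinetic discrimination among sugar acetonides).

**Step 4**
Reactants: 4 (1R)-1-[(4R,5R)-2,2-dimethyl-5-(prop-2-en-1-yl)-1,3-dioxolan-4-yl]ethane-1,2-diol
Product: 6 (4S,5R)-2,2-dimethyl-4-[(2R)-oxiran-2-yl]-5-(prop-2-en-1-yl)-1,3-dioxolane, via primary tosylate 5 (not isolated)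
Conditions: NaH (2.2 equiv), 1-(p-toluenesulfonyl)imidazole (1.05 equiv), THF, 0 °C to rt
Reagents that add atoms: none
Why: one-pot sulfonylation of the primary alkoxide followed by intramolecular Williamson closure by the secondary alkoxide should give the terminal epoxide with retention at the carbinol carbon, which becomes C3 of the target.

**Step 5**
Reactants: 6 (4S,5R)-2,2-dimethyl-4-[(2R)-oxiran-2-yl]-5-(prop-2-en-1-yl)-1,3-dioxolane
Product: 7 (1R)-1-[(4R,5R)-2,2-dimethyl-5-(prop-2-en-1-yl)-1,3-dioxolan-4-yl]but-3-en-1-ol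
Conditions: vinylMgBr (2.5 equiv), CuI (10 mol %), THF, −30 to 0 °C
Reagents that add atoms: vinylmagnesium bromide C=C[Mg]Br
Why: copper-catalysed SN2 opening of a terminal epoxide at its CH2 carbon by a vinyl Grignard reagent; the C–O stereocentre is not involved, so O3 keeps the configuration of C5 of the sugar.

**Step 6**
Reactants: 7 (1R)-1-[(4R,5R)-2,2-dimethyl-5-(prop-2-en-1-yl)-1,3-dioxolan-4-yl]but-3-en-1-ol
Product: 8 (4R,5R)-4-[(1R)-1-(benzyloxy)but-3-en-1-yl]-2,2-dimethyl-5-(prop-2-en-1-yl)-1,3-dioxolane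
Conditions: NaH, BnBr, Bu4NI (cat.), THF/DMF, 0 °C to rt
Reagents that add atoms: benzyl bromide BrCc1ccccc1
Why: Williamson etherification; the benzyl ether should survive metathesis, both oxidations and aqueous hydroxide and can be removed by hydrogenolysis before the cinnamate alkenes are introduced.

**Step 7**
Reactants: 8 (4R,5R)-4-[(1R)-1-(benzyloxy)but-3-en-1-yl]-2,2-dimethyl-5-(prop-2-en-1-yl)-1,3-dioxolane
Product: 9 (3aR,4R,8aR)-4-(benzyloxy)-2,2-dimethyl-3a,5,8,8a-tetrahydro-4H-cyclohepta[d][1,3]dioxole
Conditions: (H2IMes)(PCy3)Cl2Ru=CHPh (3 mol %), CH2Cl2 (5 mM), 40 °C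
Reagents that add atoms: none
Why: ring-closing metathesis of a 1,8-diene to a cycloheptene, favoured by the trans-dioxolane that holds the two allyl arms in reach; no stereocentre is formed.

**Step 8**
Reactants: 9 (3aR,4R,8aR)-4-(benzyloxy)-2,2-dimethyl-3a,5,8,8a-tetrahydro-4H-cyclohepta[d][1,3]dioxole
Product: 10 (3aR,4R,8aR)-4-(benzyloxy)-2,2-dimethylhexahydro-4H-cyclohepta[d][1,3]dioxole-6,7-diol (cis-diol; both facial isomers are carried on)
Conditions: OsO4 (2 mol %), NMO (1.5 equiv), acetone/H2O 4:1, rt
Reagents that add atoms: N-methylmorpholine N-oxide C[N+]1([O-])CCOCC1; water O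
Why: catalytic syn-dihydroxylation of a cis-disubstituted ring alkene; facial selectivity is irrelevant because both new carbinol centres are oxidised in the next step.

**Step 9**
Reactants: 10 (3aR,4R,8aR)-4-(benzyloxy)-2,2-dimethylhexahydro-4H-cyclohepta[d][1,3]dioxole-6,7-diol
Product: 11 (3aR,4R,8aR)-4-(benzyloxy)-2,2-dimethylhexahydrocyclohepta[d][1,3]dioxole-6,7-dione
Conditions: IBX (3 equiv), DMSO, rt
Reagents that add atoms: none
Why: IBX oxidises 1,2-diols to 1,2-diketones without glycol cleavage and under neutral conditions, which should spare the base-sensitive β-alkoxy dione.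

**Step 10**
Reactants: 11 (3aR,4R,8aR)-4-(benzyloxy)-2,2-dimethylhexahydrocyclohepta[d][1,3]dioxole-6,7-dione
Product: 13 methoxymethyl 3-O-benzyl-4,5-O-isopropylidenequinate, via potassium 3-O-benzyl-4,5-O-isopropylidenequinate 12 (not isolated)
Conditions: KOH (1.2 equiv), THF/H2O 3:1, 0 °C to rt; evaporate, azeotrope with toluene; then MOMCl (1.3 equiv), DMF, 0 °C
Reagents that add atoms: potassium hydroxide [K+].[OH-]; chloromethyl methyl ether COCCl
Why: Hydroxide adds to either carbonyl of the (hydrated) 1,2-dione and the ring CH2 on that carbon shifts to the neighbouring carbonyl carbon, so one dione carbon is extruded as the carboxylate and the other becomes C1; this is the benzilic acid rearrangement of a cycloalkane-1,2-dione, the classical ring contraction known for cyclohexane- and cycloheptane-1,2-diones and for sugar diuloses, and the carboxylate is then O-alkylated by MOMCl in the same flask. The cyclohexane is thus formed not by a cyclisation but by a 7-to-6 contraction through a bridged three-centre 1,2-shift transition state, and both modes of hydroxide attack give the same constitution because C1 ends up between the two CH2 groups either way. The new stereocentre C1 is controlled by the trans-fused acetonide, which allows only the chair with O4 and O5 equatorial and the 3-benzyloxy group axial: the bulky C(OH)2O− carbon should migrate across the ring face anti to the axial OBn and end equatorial (carboxylate cis to O5), leaving the small oxyanion axial and cis to O3, as in quinic acid. The step needs addition and shift to outrun enolisation with E1cB loss of a β-oxygen; aqueous hydroxide at 0 °C keeps the dione largely as its hydrate, the C5–O bond is tethered and held equatorial (poor overlap for elimination), and benzyloxide is a poor leaving group. Carboxylate alkylation is chemoselective over the tertiary hydroxyl, which stays free for the later acylation.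

**Step 11**
Reactants: 13 methoxymethyl 3-O-benzyl-4,5-O-isopropylidenequinate
Product: 14 methoxymethyl 4,5-O-isopropylidenequinate
Conditions: H2 (1 atm), 10% Pd/C, EtOAc, rt
Reagents that add atoms: none
Why: hydrogenolysis of the benzyl ether at a stage without alkenes; the MOM ester and the acetonide are inert to these conditions.

**Step 12**
Reactants: 15 caffeic acid
Product: 16 (E)-3-(3,4-diacetoxyphenyl)prop-2-enoic acid
Conditions: Ac2O, pyridine, rt; then H2O
Reagents that add atoms: acetic anhydride CC(=O)OC(C)=O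
Why: acetylation of both phenols (any mixed anhydride is hydrolysed in the aqueous work-up); the E-alkene is untouched.

**Step 13**
Reactants: 16 (E)-3-(3,4-diacetoxyphenyl)prop-2-enoic acid
Product: 17 (E)-3-(3,4-diacetoxyphenyl)prop-2-enoyl chloride
Conditions: (COCl)2 (1.5 equiv), DMF (cat.), CH2Cl2, 0 °C to rt
Reagents that add atoms: oxalyl chloride O=C(Cl)C(Cl)=O
Why: acid chloride formation through the chloroiminium catalyst; aryl acetates and the E-alkene are stable to it.

**Step 14**
Reactants: 14 methoxymethyl 4,5-O-isopropylidenequinate; 17 (E)-3-(3,4-diacetoxyphenyl)prop-2-enoyl chloride (3 equiv)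
Product: 18 methoxymethyl 1,3-bis-O-[(E)-3-(3,4-diacetoxyphenyl)prop-2-enoyl]-4,5-O-isopropylidenequinate
Conditions: pyridine, DMAP (0.5 equiv), CH2Cl2, rt to 40 °C
Reagents that add atoms: none
Why: DMAP-catalysed acylation of the secondary 3-OH and the hindered tertiary 1-OH with an excess of the acid chloride, as precedented for 1-O-cinnamoylation of quinic acid derivatives; O4 and O5 are blocked by the acetonide and no stereocentre is touched.

**Step 15**
Reactants: 18 methoxymethyl 1,3-bis-O-[(E)-3-(3,4-diacetoxyphenyl)prop-2-enoyl]-4,5-O-isopropylidenequinate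
Product: 19 1,3-di-O-caffeoylquinic acid
Conditions: 2 M aq. HCl/THF 1:3, rt
Reagents that add atoms: none
Why: acid hydrolysis should remove the four aryl acetates, the strained trans-fused acetonide and the acetal-type MOM ester while the two cinnamate esters persist, the global deprotection precedented for caffeoylquinic acids; acidic medium disfavours acyl migration.

**Compound list**
1 | 2-deoxy-D-glucose (pyranose, anomeric mixture) | OC[C@H]1OC(O)C[C@@H](O)[C@@H]1O | starting material
2 | (2R,3S,4R)-hept-6-ene-1,2,3,4-tetrol | C=CC[C@@H](O)[C@H](O)[C@H](O)CO | intermediate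
3 | (4S,4'R,5R)-2,2,2',2'-tetramethyl-5-(prop-2-en-1-yl)-4,4'-bi(1,3-dioxolane) | C=CC[C@H]1OC(C)(C)O[C@@H]1[C@H]1COC(C)(C)O1 | intermediate
4 | (1R)-1-[(4R,5R)-2,2-dimethyl-5-(prop-2-en-1-yl)-1,3-dioxolan-4-yl]ethane-1,2-diol | C=CC[C@H]1OC(C)(C)O[C@@H]1[C@H](O)CO | intermediate
5 | primary tosylate of 4, (2R)-2-[(4R,5R)-2,2-dimethyl-5-(prop-2-en-1-yl)-1,3-dioxolan-4-yl]-2-hydroxyethyl 4-methylbenzenesulfonate (not isolated) | C=CC[C@H]1OC(C)(C)O[C@@H]1[C@H](O)COS(=O)(=O)c1ccc(C)cc1 | intermediate
6 | (4S,5R)-2,2-dimethyl-4-[(2R)-oxiran-2-yl]-5-(prop-2-en-1-yl)-1,3-dioxolane | C=CC[C@H]1OC(C)(C)O[C@@H]1[C@H]1CO1 | intermediate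
7 | (1R)-1-[(4R,5R)-2,2-dimethyl-5-(prop-2-en-1-yl)-1,3-dioxolan-4-yl]but-3-en-1-ol | C=CC[C@@H](O)[C@H]1OC(C)(C)O[C@@H]1CC=C | intermediate
8 | (4R,5R)-4-[(1R)-1-(benzyloxy)but-3-en-1-yl]-2,2-dimethyl-5-(prop-2-en-1-yl)-1,3-dioxolane | C=CC[C@@H](OCc1ccccc1)[C@H]1OC(C)(C)O[C@@H]1CC=C | intermediate
9 | (3aR,4R,8aR)-4-(benzyloxy)-2,2-dimethyl-3a,5,8,8a-tetrahydro-4H-cyclohepta[d][1,3]dioxole (trans-fused; OBn cis to the adjacent acetonide oxygen) | C1=CC[C@@H](OCc2ccccc2)[C@H]3OC(C)(C)O[C@@H]3C1 | intermediate
10 | (3aR,4R,8aR)-4-(benzyloxy)-2,2-dimethylhexahydro-4H-cyclohepta[d][1,3]dioxole-6,7-diol (cis-6,7-diol, both facial isomers) | OC1C[C@@H](OCc2ccccc2)[C@H]3OC(C)(C)O[C@@H]3CC1O | intermediate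
11 | (3aR,4R,8aR)-4-(benzyloxy)-2,2-dimethylhexahydrocyclohepta[d][1,3]dioxole-6,7-dione | O=C1C[C@@H](OCc2ccccc2)[C@H]3OC(C)(C)O[C@@H]3CC1=O | intermediate
12 | potassium 3-O-benzyl-4,5-O-isopropylidenequinate (not isolated) | [K+].[O-]C(=O)[C@]1(O)C[C@@H](OCc2ccccc2)[C@H]3OC(C)(C)O[C@@H]3C1 | intermediate
13 | methoxymethyl 3-O-benzyl-4,5-O-isopropylidenequinate | COCOC(=O)[C@]1(O)C[C@@H](OCc2ccccc2)[C@H]3OC(C)(C)O[C@@H]3C1 | intermediate
14 | methoxymethyl 4,5-O-isopropylidenequinate | COCOC(=O)[C@]1(O)C[C@@H](O)[C@H]2OC(C)(C)O[C@@H]2C1 | intermediate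
15 | caffeic acid | OC(=O)/C=C/c1ccc(O)c(O)c1 | starting material
16 | (E)-3-(3,4-diacetoxyphenyl)prop-2-enoic acid | OC(=O)/C=C/c1ccc(OC(C)=O)c(OC(C)=O)c1 | intermediate
17 | (E)-3-(3,4-diacetoxyphenyl)prop-2-enoyl chloride | ClC(=O)/C=C/c1ccc(OC(C)=O)c(OC(C)=O)c1 | intermediate
18 | methoxymethyl 1,3-bis-O-[(E)-3-(3,4-diacetoxyphenyl)prop-2-enoyl]-4,5-O-isopropylidenequinate | COCOC(=O)[C@]1(OC(=O)/C=C/c2ccc(OC(C)=O)c(OC(C)=O)c2)C[C@@H](OC(=O)/C=C/c2ccc(OC(C)=O)c(OC(C)=O)c2)[C@H]2OC(C)(C)O[C@@H]2C1 | intermediate
19 | 1,3-di-O-caffeoylquinic acid | O=C(/C=C/c1ccc(O)c(O)c1)O[C@@H]1C[C@@](OC(=O)/C=C/c2ccc(O)c(O)c2)(C(=O)O)C[C@@H](O)[C@@H]1O | target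

**Step count**
Total: 15 steps. Longest linear sequence: 13 steps (steps 1–11, 14, 15).

**Steps most likely to fail**

Step 10. Enolisation of the dione toward C2 and E1cB expulsion of the axial benzyloxide (leading toward tropolone-type aromatisation) may outrun hydroxide addition and the 1,2-shift, or the shift may occur across the wrong ring face. The fallback sets out from dione 11 and contracts the ring without an enolate next to a β-oxygen. Condensation with TsNHNH2 (1 equiv, MeOH, 0 °C) should give the mono-tosylhydrazone F1, and aqueous NaOH/CH2Cl2 then gives the α-diazoketone F2; both regioisomers converge. Photochemical Wolff rearrangement in THF/H2O gives the ring-contracted cyclohexanecarboxylic acid F3, whose C1 configuration does not matter. Oxidative decarboxylation of its dianion (LDA, 2.2 equiv; O2; acidic work-up) gives the cyclohexanone F4. Vinylcerium (vinylMgBr, CeCl3, −78 °C) should add from the equatorial side, anti to the axial 3-OBn, to give the tertiary vinyl carbinol F5 with the axial hydroxyl. Ozonolysis (O3, then Me2S) gives the α-hydroxy aldehyde F6. Pinnick oxidation and neutralisation with KHCO3 return to the potassium carboxylate 12, which is alkylated with MOMCl to 13 as in step 10.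

Step 9. Glycol C–C cleavage or over-oxidation during the double oxidation, and enolisation of the dione on isolation, may erode the material. The fallback sets out from cycloheptene 9 and avoids the vicinal diol. Ru-catalysed ketohydroxylation (RuCl3 cat., Oxone, NaHCO3, EtOAc/MeCN/H2O) should give the α-hydroxy ketone F7 as an isomer mixture. Oxidation of this single carbinol with the periodinane DMP (NaHCO3, CH2Cl2) comes back to dione 11.

Step 14. Acylation may stall at the 3-mono-ester because the tertiary 1-hydroxyl next to the ester is hindered toward the bulky cinnamoyl chloride. The fallback sets out from diol 14 and builds the cinnamate alkenes after acylation with a small acyl halide. Bromoacetyl bromide/pyridine (CH2Cl2, 0 °C) should give the bis(bromoacetate) F8. Arbuzov reaction with P(OEt)3 (110 °C) gives the bis(diethylphosphonoacetate) F9. Horner–Wadsworth–Emmons olefination with 3,4-diacetoxybenzaldehyde (LiCl, i-Pr2NEt, MeCN) gives the E,E-bis-cinnamate 18, where the route is rejoined.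

**Further compounds**
F1 | step 10 | mono-tosylhydrazone of dione 11 (one regioisomer shown) | Cc1ccc(cc1)S(=O)(=O)NN=C1C[C@@H](OCc2ccccc2)[C@H]3OC(C)(C)O[C@@H]3CC1=O
F2 | step 10 | α-diazoketone from 11 (one regioisomer shown) | [N-]=[N+]=C1C[C@@H](OCc2ccccc2)[C@H]3OC(C)(C)O[C@@H]3CC1=O
F3 | step 10 | 3-O-benzyl-4,5-O-isopropylidene-1-deoxyquinic acid (C1 epimers) | OC(=O)C1C[C@@H](OCc2ccccc2)[C@H]3OC(C)(C)O[C@@H]3C1
F4 | step 10 | 3-benzyloxy-4,5-(isopropylidenedioxy)cyclohexanone (quinic numbering, trans-fused acetonide) | O=C1C[C@@H](OCc2ccccc2)[C@H]3OC(C)(C)O[C@@H]3C1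
F5 | step 10 | 1-vinyl carbinol (vinyl equatorial, OH axial and cis to O3) | C=C[C@]1(O)C[C@@H](OCc2ccccc2)[C@H]3OC(C)(C)O[C@@H]3C1
F6 | step 10 | 3-O-benzyl-4,5-O-isopropylidenequinic aldehyde (1-hydroxy-1-carbaldehyde) | O=C[C@]1(O)C[C@@H](OCc2ccccc2)[C@H]3OC(C)(C)O[C@@H]3C1
F7 | step 9 | α-hydroxy ketone from 9 (regio- and stereoisomer mixture, one constitution shown) | O=C1C[C@@H](OCc2ccccc2)[C@H]3OC(C)(C)O[C@@H]3CC1O
F8 | step 14 | methoxymethyl 1,3-bis-O-(bromoacetyl)-4,5-O-isopropylidenequinate | COCOC(=O)[C@]1(OC(=O)CBr)C[C@@H](OC(=O)CBr)[C@H]2OC(C)(C)O[C@@H]2C1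
F9 | step 14 | methoxymethyl 1,3-bis-O-[(diethoxyphosphoryl)acetyl]-4,5-O-isopropylidenequinate | COCOC(=O)[C@]1(OC(=O)CP(=O)(OCC)OCC)C[C@@H](OC(=O)CP(=O)(OCC)OCC)[C@H]2OC(C)(C)O[C@@H]2C1
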